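**Strategy.** The benzene ring of the 2H-chromene carries oxygen at C7 and C8a and the phenethyl carbon at C5, all ortho/para to the ester carbon C6, so C5 is a masked phenol carbon of methyl 2,4,6-trihydroxybenzoate. The route rests on cutting the C5–CH2 bond of the 4-hydroxyphenethyl chain. The key step, a B-alkyl Suzuki–Miyaura coupling, joins the C5 triflate of the fully substituted chromene ester (activated by the ortho ester) to the 9-BBN adduct of 4-acetoxystyrene and, after in-flask deacetylation, gives the target directly. The triflate comes from the symmetric phloroglucinol ester by O-propargylation, C-prenylation, site-selective triflation and propargyl Claisen cyclisation.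

Key step: step 5

Remark: the target has no stereocentre and no stereogenic double bond (the chromene C3=C4 bond is ring-locked), so no stereocontrol is required. Compounds 1, 2, 4, 10 and 11 are taken as commercial.

**Step 1**
Reactants: 1 methyl 2,4,6-trihydroxybenzoate; 2 3-chloro-3-methylbut-1-yne
Product: 3 methyl 2,6-dihydroxy-4-[(2-methylbut-3-yn-2-yl)oxy]benzoate
Conditions: 2 (1.2 equiv), K2CO3 (1.1 equiv), KI (cat.), CuI (cat.), acetone, 50 °C
Reagents that add atoms: none
Why: Copper-assisted Williamson-type O-propargylation should take place at the 4-OH, the most acidic hydroxyl and the only one not hydrogen-bonded to the ester, and the product keeps the mirror symmetry of 1.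

**Step 2**
Reactants: 3 methyl 2,6-dihydroxy-4-[(2-methylbut-3-yn-2-yl)oxy]benzoate; 4 1-bromo-3-methylbut-2-ene (prenyl bromide)
Product: 5 methyl 2,6-dihydroxy-3-(3-methylbut-2-en-1-yl)-4-[(2-methylbut-3-yn-2-yl)oxy]benzoate
Conditions: NaH (1.0 equiv), toluene, 0 °C; then 4 (1.0 equiv), 0 °C to rt
Reagents that add atoms: none
Why: Ortho C-alkylation of a sodium phenoxide as a tight ion pair in a non-polar solvent (SN2 at the primary allylic carbon) should place the prenyl group on the ring carbon between two oxygens, and because C3 and C5 of 3 are equivalent only one mono-C-prenyl product can form.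

**Step 3**
Reactants: 5 methyl 2,6-dihydroxy-3-(3-methylbut-2-en-1-yl)-4-[(2-methylbut-3-yn-2-yl)oxy]benzoate
Product: 6 methyl 2-hydroxy-3-(3-methylbut-2-en-1-yl)-4-[(2-methylbut-3-yn-2-yl)oxy]-6-{[(trifluoromethyl)sulfonyl]oxy}benzoate
Conditions: PhNTf2 (1.05 equiv), Et3N, DMAP (cat.), CH2Cl2, 0 °C to rt
Reagents that add atoms: N-phenylbis(trifluoromethanesulfonimide), O=S(=O)(N(c1ccccc1)S(=O)(=O)C(F)(F)F)C(F)(F)F
Why: Phenol O-sulfonylation with the bulky, mild triflimide should favour the C6 hydroxyl, whose second ortho neighbour is C5–H, over the C2 hydroxyl, which is buttressed by the prenyl CH2, and the remaining chelated hydroxyl should resist a second triflation.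

**Step 4**
Reactants: 6 methyl 2-hydroxy-3-(3-methylbut-2-en-1-yl)-4-[(2-methylbut-3-yn-2-yl)oxy]-6-{[(trifluoromethyl)sulfonyl]oxy}benzoate
Product: 9 methyl 7-hydroxy-2,2-dimethyl-8-(3-methylbut-2-en-1-yl)-5-{[(trifluoromethyl)sulfonyl]oxy}-2H-chromene-6-carboxylate, via allenylphenol 7 (not isolated), via ortho-quinone methide 8 (not isolated)
Conditions: o-xylene, 140 °C
Reagents that add atoms: none
Why: Aryl propargyl ether Claisen rearrangement to C5, the only free ortho carbon, then tautomerisation to 7, a 1,5-hydrogen shift to 8 and oxa-6π electrocyclisation should give the 2,2-dimethylchromene, with the prenyl group at C3 blocking the other ortho position.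

**Step 5**
Reactants: 9 methyl 7-hydroxy-2,2-dimethyl-8-(3-methylbut-2-en-1-yl)-5-{[(trifluoromethyl)sulfonyl]oxy}-2H-chromene-6-carboxylate; 10 4-acetoxystyrene; 11 9-borabicyclo[3.3.1]nonane (9-BBN)
Product: 14 methyl 7-hydroxy-5-[2-(4-hydroxyphenyl)ethyl]-2,2-dimethyl-8-(3-methylbut-2-en-1-yl)-2H-chromene-6-carboxylate, via alkylborane 12 (not isolated), via aryl acetate 13 (not isolated)
Conditions: 10 (1.6 equiv), 11 (1.5 equiv), THF, 0 °C to rt; then 9, Pd(OAc)2 (5 mol %), SPhos (10 mol %), 3 M aq. K3PO4 (4 equiv), THF, 65 °C; then MeOH, 40 °C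
Reagents that add atoms: none
Why: Anti-Markovnikov hydroboration of styrene 10 with 9-BBN gives the primary alkylborane 12; Pd(0)/SPhos then inserts into the C5–OTf bond of 9, the base-activated borate transfers its primary alkyl group to palladium, and reductive elimination forms the C5–CH2 bond. This is a B-alkyl Suzuki–Miyaura coupling of an aryl triflate, the closest known reaction type being the coupling of ortho-carbonyl aryl triflates with alkyl-9-BBN reagents. No ring is closed and no stereocentre is formed. The step needs chemoselectivity: all B–H is consumed by the excess of 10 before 9 is added, so the prenyl and chromene double bonds and the free phenol of 9 never meet a hydroborating agent. Coupling must outrun triflate S–O cleavage and β-hydride elimination, which the ortho ester (faster oxidative addition), the phosphate base and the bulky electron-rich biarylphosphine should secure. Methanol added at the end removes the aryl acetate of 13 by base-catalysed transesterification, while the doubly ortho-substituted, hydrogen-bonded methyl ester should be left alone.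

**Compound list**
1 | methyl 2,4,6-trihydroxybenzoate | COC(=O)c1c(O)cc(O)cc1O | starting material
2 | 3-chloro-3-methylbut-1-yne | C#CC(C)(C)Cl | starting material
3 | methyl 2,6-dihydroxy-4-[(2-methylbut-3-yn-2-yl)oxy]benzoate | COC(=O)c1c(O)cc(OC(C)(C)C#C)cc1O | intermediate
4 | 1-bromo-3-methylbut-2-ene (prenyl bromide) | CC(C)=CCBr | starting material
5 | methyl 2,6-dihydroxy-3-(3-methylbut-2-en-1-yl)-4-[(2-methylbut-3-yn-2-yl)oxy]benzoate | COC(=O)c1c(O)c(CC=C(C)C)c(OC(C)(C)C#C)cc1O | intermediate
6 | methyl 2-hydroxy-3-(3-methylbut-2-en-1-yl)-4-[(2-methylbut-3-yn-2-yl)oxy]-6-{[(trifluoromethyl)sulfonyl]oxy}benzoate | COC(=O)c1c(O)c(CC=C(C)C)c(OC(C)(C)C#C)cc1OS(=O)(=O)C(F)(F)F | intermediate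
7 | methyl 2,4-dihydroxy-5-(3-methylbuta-1,2-dien-1-yl)-3-(3-methylbut-2-en-1-yl)-6-{[(trifluoromethyl)sulfonyl]oxy}benzoate (allenylphenol) | COC(=O)c1c(O)c(CC=C(C)C)c(O)c(C=C=C(C)C)c1OS(=O)(=O)C(F)(F)F | intermediate (not isolated)
8 | methyl (3Z)-6-hydroxy-3-(3-methylbut-2-en-1-ylidene)-5-(3-methylbut-2-en-1-yl)-4-oxo-2-{[(trifluoromethyl)sulfonyl]oxy}cyclohexa-1,5-diene-1-carboxylate (ortho-quinone methide) | COC(=O)C1=C(OS(=O)(=O)C(F)(F)F)/C(=C/C=C(C)C)C(=O)C(CC=C(C)C)=C1O | intermediate (not isolated)
9 | methyl 7-hydroxy-2,2-dimethyl-8-(3-methylbut-2-en-1-yl)-5-{[(trifluoromethyl)sulfonyl]oxy}-2H-chromene-6-carboxylate | COC(=O)c1c(O)c(CC=C(C)C)c2c(c1OS(=O)(=O)C(F)(F)F)C=CC(C)(C)O2 | intermediate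
10 | 4-acetoxystyrene (4-ethenylphenyl acetate) | CC(=O)Oc1ccc(C=C)cc1 | starting material
11 | 9-borabicyclo[3.3.1]nonane (9-BBN, monomer shown; used as the commercial dimer or THF solution) | B1C2CCCC1CCC2 | starting material
12 | 4-[2-(9-borabicyclo[3.3.1]nonan-9-yl)ethyl]phenyl acetate | CC(=O)Oc1ccc(CCB2C3CCCC2CCC3)cc1 | intermediate (not isolated)
13 | methyl 5-[2-(4-acetoxyphenyl)ethyl]-7-hydroxy-2,2-dimethyl-8-(3-methylbut-2-en-1-yl)-2H-chromene-6-carboxylate | COC(=O)c1c(O)c(CC=C(C)C)c2c(c1CCc1ccc(OC(C)=O)cc1)C=CC(C)(C)O2 | intermediate (not isolated)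
14 | methyl 7-hydroxy-5-[2-(4-hydroxyphenyl)ethyl]-2,2-dimethyl-8-(3-methylbut-2-en-1-yl)-2H-chromene-6-carboxylate (CNP0133674.0) | COC(=O)c1c(O)c(CC=C(C)C)c2c(c1CCc1ccc(O)cc1)C=CC(C)(C)O2 | target

**Total step count:** 5. **Longest linear sequence:** 5 steps (1 → 3 → 5 → 6 → 9 → 14).

**Steps most likely to fail**

1. Step 5 (key coupling). Oxidative addition into the doubly ortho-flanked C5–OTf bond of the phenoxide form of 9 may be slower than base-induced S–O cleavage of the triflate and than β-hydride elimination from the alkylpalladium, so that detriflation or reduction could outrun coupling. The fallback sets out from 9 and removes the phenoxide from the coupling partner. Compound 9 would be acetylated (Ac2O, Et3N, DMAP, CH2Cl2) to methyl 7-acetoxy-2,2-dimethyl-8-(3-methylbut-2-en-1-yl)-5-{[(trifluoromethyl)sulfonyl]oxy}-2H-chromene-6-carboxylate F1, a neutral and more electron-poor triflate. F1 would be coupled with alkylborane 12 under water-free conditions (Pd(OAc)2, SPhos, powdered K3PO4, THF/DMF, 60 °C) to give methyl 7-acetoxy-5-[2-(4-acetoxyphenyl)ethyl]-2,2-dimethyl-8-(3-methylbut-2-en-1-yl)-2H-chromene-6-carboxylate F2. Methanolysis of both aryl acetates (K2CO3 cat., MeOH, rt) would come back to the route at 14.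

2. Step 3 (site-selective triflation). Discrimination between the two ester-chelated hydroxyls of 5 may be insufficient, so that sulfonylation could occur at the wrong oxygen or at both. The fallback sets out from the symmetric diol 3, whose two hydroxyls are equivalent. Mono-triflation (PhNTf2, 1.0 equiv, Et3N, DMAP cat., CH2Cl2) would give methyl 2-hydroxy-4-[(2-methylbut-3-yn-2-yl)oxy]-6-{[(trifluoromethyl)sulfonyl]oxy}benzoate F3 without any regiochemical question. Ortho C-prenylation of its sodium phenoxide with 4 (NaH, toluene) would then place the prenyl group next to the only remaining hydroxyl and come back to the route at 6.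

3. Step 2 (C-prenylation). O-alkylation and a second C-alkylation may compete with mono-C-prenylation of the phenoxide. The fallback sets out from 1 and reverses the order, using electrophilic aromatic substitution in place of phenoxide alkylation. Friedel–Crafts prenylation of 1 with 2-methylbut-3-en-2-ol (BF3·OEt2, dioxane, rt) would give methyl 2,4,6-trihydroxy-3-(3-methylbut-2-en-1-yl)benzoate F4. Selective O-propargylation of its non-chelated 4-OH with 2 (K2CO3, KI cat., CuI cat., acetone, 50 °C) would come back to the route at 5.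

**Further compounds**
F1 | step 5 | methyl 7-acetoxy-2,2-dimethyl-8-(3-methylbut-2-en-1-yl)-5-{[(trifluoromethyl)sulfonyl]oxy}-2H-chromene-6-carboxylate | COC(=O)c1c(OC(C)=O)c(CC=C(C)C)c2c(c1OS(=O)(=O)C(F)(F)F)C=CC(C)(C)O2
F2 | step 5 | methyl 7-acetoxy-5-[2-(4-acetoxyphenyl)ethyl]-2,2-dimethyl-8-(3-methylbut-2-en-1-yl)-2H-chromene-6-carboxylate | COC(=O)c1c(OC(C)=O)c(CC=C(C)C)c2c(c1CCc1ccc(OC(C)=O)cc1)C=CC(C)(C)O2
F3 | step 3 | methyl 2-hydroxy-4-[(2-methylbut-3-yn-2-yl)oxy]-6-{[(trifluoromethyl)sulfonyl]oxy}benzoate | COC(=O)c1c(O)cc(OC(C)(C)C#C)cc1OS(=O)(=O)C(F)(F)F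
F4 | step 2 | methyl 2,4,6-trihydroxy-3-(3-methylbut-2-en-1-yl)benzoate | COC(=O)c1c(O)cc(O)c(CC=C(C)C)c1O
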